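Watch how much of the approach to the plateau your flask gets, not the clock.

all flasks: gas phase 46 mM (held)
- Tuesday's: starting material 1 M; protic impurity 0.067 M; free catalyst 1 mM; run made earlier
- Monday's: starting material 1 M; protic impurity 0.15 M; free catalyst 1 mM; run made earlier
- Thursday's: starting material 1 M; protic impurity 0.10 M; free catalyst 0.50 mM; run made earlier
- flask: starting material 1.0 M; protic impurity 0.100 M; free catalyst 1.0 mM; time 8.0 min

- Tuesday's (time / min: target / %): 0.667: 43; 1.33: 71; 2.00: 76; 3.00: 87; 4.00: 93; 5.00: 91
- Monday's (time / min: target / %): 0.667: 38; 1.33: 60; 2.00: 71; 3.00: 78; 4.00: 83; 5.00: 86
- Thursday's (time / min: target / %): 0.417: 15; 0.667: 24; 1.33: 42; 2.50: 60; 5.00: 84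

(standard deviation of a reading: 2 percentage points)

- at the start none of the gas phase is in solution

- teal: doubling the saturation concentration of gas phase, all else as stated
- green: doubling the transfer coefficient of the gas phase, all else as stated
- blue: doubling the amount of free catalyst, all else as stated

- how much target there is at 8.0 min, in percent of the starting material charged
- the change that raises the amount of target at 8.0 min, in percent of the starting material charged most ("none" if none brings more than 2 percentage points) (teal / green / blue / none)
- amount of target at 8.0 min, in percent of the starting material charged, after blue

1. Work in fractions of the charge. Tuesday's run ends near 91% and Monday's near 86%, while the charge less the protic impurity is 93.3% and 85.0%. So take the room for this flask as 90.0%.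

2. Inside the room, treat the approach as pseudo-first-order. Thursday's 60% at 2.50 min, scaled by free catalyst and time, gives this flask an approach count of 7.03, the number of time constants it gets. The unfilled share of the room is exp(−count), here 0.0885%.

3. Test it on Monday's run: at 2.00 min the count is 1.76, which gives 70.3%. The reading is 71%, with a scatter of 2 percentage points.

4. My figure for this flask is 89.9%. The unfilled part is 0.08 points, less than the margin of 2 points, so if the room stays, I choose none.

5. The forecast gives 90%, none, and 90% after blue: "Teal, green and blue all only speed up a finished reaction".

6. The flask gives 89.9%, none, and 90.0% after blue.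

    free catalyst → spent catalyst (k = 3.40 × 10⁻⁵ s⁻¹)
    gas phase ⇌ dissolved gas, rate k2*(csat - [dissolved gas]) (kL = 11.0 s⁻¹)
    starting material + dissolved gas + free catalyst → free catalyst + target (k = 340 M⁻² s⁻¹)
    starting material + protic impurity → quenched substrate (k = 1.70 M⁻¹ s⁻¹)

This flask holds 0.0540% of starting material at 8.00 min, against 0.0796% of the charge unfilled by the count.

7. Cut the free catalyst to 0.400 mM and the count falls to 2.81, which gives 84.6% target with 5.42% unfilled. That flask gives 85.4%, with 4.63% of starting material left.

The earlier runs and the new flask were computed for an exercise; the scatter is artificial.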